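The data are simulated for an exercise; scatter was added.

At 6.0 min I have to say how much target stands in the flasks below, yet the two earlier runs stop at 4.00 min.

| flask | starting material | coupling partner | initiator | remark | time |
|---|---|---|---|---|---|
| autumn | 0.043 M | 1.3 equiv | 1.4 mol% | run made earlier |  |
| spring | 1.2 M | 1.3 equiv | 1.4 mol% | run made earlier |  |
| theta | 0.030 M | 1.30 equiv | 1.4 mol% |  | 6.0 min |
| delta | 0.10 M | 1.30 equiv | 1.4 mol% |  | 6.0 min |
| gamma | 0.30 M | 1.30 equiv | 1.4 mol% |  | 6.0 min |
| eta | 1.0 M | 1.30 equiv | 1.4 mol% |  | 6.0 min |

| run | time / min | target / % | starting material / % |
|---|---|---|---|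
| autumn | 1.00 | 7.6 | 31.5 |
| autumn | 2.00 | 10.7 | 24.1 |
| autumn | 3.00 | 13.7 | 23.4 |
| autumn | 4.00 | 15.5 | 22.9 |
| spring | 0.500 | 18.6 | 38.9 |
| spring | 1.33 | 26.2 | 20.7 |
| spring | 2.50 | 31.8 | 17.8 |
| spring | 4.00 | 36.8 | 15.8 |

(scatter of a reading: 0.3 percentage points)

- [target] at the end for theta, delta, gamma, eta, in this order
- the shape of the row from first to last (falls, then rises / rises all the way / rises, then falls / falls all the way / hardly changes)

- percent here means starting material units held: one ended chains B counts as two
- candidate steps: starting material + second chain carrier -> by-product + first chain carrier; initiator -> 2 initiating radical; starting material -> decomposition product; starting material + initiating radical -> capped initiator + first chain carrier; coupling partner + first chain carrier <-> target + second chain carrier; 2 second chain carrier -> ended chains A; starting material <-> dormant form; 2 first chain carrier -> ended chains B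
- "hardly changes" means that all values lie within two and a half points (for a concentration: within two and a half percent of the largest)

Starting material is the limiting reagent, with coupling partner at 1.3 equiv. I therefore compare P, the target in percent of the starting material charged, at 4.00 min, the last time both runs read. The bench rule for a chain ended by pairs of carriers says that, at fixed loading, equivalents and time and while little has reacted, P goes as the square root of the charge c. Spring has 27.9 times the charge of autumn, so the rule asks for a factor of 5.28 in P. But the readings, 36.8 % in spring and 15.5 % in autumn, give 2.37, so over this span the rule stops working.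

I keep the measured slope instead. Read off these two readings, the logarithm of that ratio of P over the logarithm of the ratio of charges is 0.260, and this yield exponent n is what I carry. I take it that at this loading, with these equivalents and at a fixed time, P goes as c to the power n, so that target concentration, P times c, goes as c to the power one plus n. Eta against theta is then a factor of 2.49 in P and 82.9 in concentration, so my row rises all the way. I am assuming that n holds outside the runs: theta has 0.698 of the autumn charge, and the asked time is 1.50 times the last reading.

The forecast gives 0.0051 M, 0.023 M, 0.089 M and 0.4 M, shape rises all the way, on the ground that “Yield and charge both increase”. Its eta stands at 78.4 times its theta, less than my 82.9.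

The flasks give 0.00514 M, 0.0242 M, 0.0950 M and 0.409 M, shape rises all the way.

    starting material + second chain carrier → by-product + first chain carrier (k = 6900 M⁻¹ s⁻¹)
    initiator → 2 initiating radical (k = 5.00 × 10⁻⁴ s⁻¹)
    starting material → decomposition product (k = 2.50 × 10⁻⁶ s⁻¹)
    starting material + initiating radical → capped initiator + first chain carrier (k = 2.10 × 10⁵ M⁻¹ s⁻¹)
    coupling partner + first chain carrier ⇌ target + second chain carrier (K = 0.110, k = 40000 M⁻¹ s⁻¹)
    2 second chain carrier → ended chains A (k = 2.00 × 10⁶ M⁻¹ s⁻¹)
    starting material ⇌ dormant form (K = 2.60, k = 0.0270 s⁻¹)
    2 first chain carrier → ended chains B (k = 2.60 × 10⁶ M⁻¹ s⁻¹)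

Eta ends with 40.9 % target beside 43.2 % dormant form. The exponent 0.260 gave 2.49 for eta over theta in P, and the flasks hold 2.39. For gamma against delta it gives 1.33, and gamma holds 31.7 % target against 24.2 % in delta, a factor of 1.31.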